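**Retrosynthetic overview**
1. The target 17 comes from tetrabenzyl ether 16 by one neutral hydrogenolysis; the two methyl ethers stay.
2. Ring C of the flavanone is cut at C3–C4 and O1–C2, giving ortho-hydroxybenzaldehyde 13 and 4-ethynylanisole 14 (one-pot alkyne hydroacylation, then asymmetric oxa-Michael closure).
3. Enabling feature: O1 sits on C8a, ortho to C4a, which carries C4. In 13 this phenol chelates rhodium for activation of the formyl C–H bond (future C4) and then closes ring C at C2; the other ortho oxygen (future 5-OH) is benzylated, which fixes 6-aryl over 8-aryl connectivity.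
4. 13 comes from ortho-formylation of phenol 11, whose 4-aryl-3,5-bis(benzyloxy)phenol ring has two equivalent ortho positions; 11 comes from Negishi coupling of bromoflavone 5 with the arylzinc made from 7.
5. Ring order: ring C of the flavone first (steps 1–2), then the biaryl bond (step 4), then ring C of the flavanone with C2 (step 7).

Key step: step 7

Remark 1: the biaryl axis carries three small ortho substituents and is taken to rotate freely, so C2 is the only stereoelement.
Remark 2: the pseudoenantiomer of the cinchona thiourea that delivers the 2S face is fixed in a first screen, and the route is written for it.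
Remark 3: compounds 1, 2, 6 and 14 are taken as catalogue chemicals.

**Step 1**
Reactants: 1 1-[2,4-bis(benzyloxy)-6-hydroxyphenyl]ethan-1-one; 2 3-bromo-4-methoxybenzaldehyde
Product: 3 (2E)-1-[2,4-bis(benzyloxy)-6-hydroxyphenyl]-3-(3-bromo-4-methoxyphenyl)prop-2-en-1-one
Conditions: KOH (aq, 3 equiv), EtOH–THF, 25 °C; aq HCl work-up
Reagents that add atoms: none
Why: Claisen–Schmidt condensation; the methyl ketone enolate adds to the non-enolisable aldehyde and E1cB dehydration should give the (E)-enone, the hydrogen-bonded ortho phenol needing no protection.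

**Step 2**
Reactants: 3 (2E)-1-[2,4-bis(benzyloxy)-6-hydroxyphenyl]-3-(3-bromo-4-methoxyphenyl)prop-2-en-1-one
Product: 5 5,7-bis(benzyloxy)-2-(3-bromo-4-methoxyphenyl)-4H-chromen-4-one, via racemic flavanone 4 (not isolated)
Conditions: I2 (10 mol %), DMSO, 130 °C
Reagents that add atoms: none
Why: Iodine-catalysed oxidative cyclisation of a 2'-hydroxychalcone; oxa-Michael closure to flavanone 4 and iodine-mediated dehydrogenation should give the flavone, with DMSO as terminal oxidant and the aryl bromide and benzyl ethers untouched.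

**Step 3**
Reactants: 6 3,5-bis(benzyloxy)phenol
Product: 7 [3,5-bis(benzyloxy)phenoxy]tri(propan-2-yl)silane
Conditions: TIPSCl, imidazole, DMF, 25 °C
Reagents that add atoms: chlorotri(propan-2-yl)silane (TIPSCl), CC(C)[Si](Cl)(C(C)C)C(C)C
Why: Silylation of the phenol; the bulky silyl ether removes the acidic proton and shields both positions next to it, so the next step can only metalate between the two benzyloxy groups.

**Step 4**
Reactants: 7 [3,5-bis(benzyloxy)phenoxy]tri(propan-2-yl)silane; 5 5,7-bis(benzyloxy)-2-(3-bromo-4-methoxyphenyl)-4H-chromen-4-one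
Product: 10 5,7-bis(benzyloxy)-2-{2',6'-bis(benzyloxy)-6-methoxy-4'-[tri(propan-2-yl)silyloxy]biphenyl-3-yl}-4H-chromen-4-one, via aryllithium 8 (not isolated), via arylzinc chloride 9 (not isolated)
Conditions: 7 (1.3 equiv), n-BuLi, THF, 0 °C; ZnCl2, 0 to 25 °C; then 5, Pd2(dba)3 (2 mol %), RuPhos (8 mol %), THF, 65 °C
Reagents that add atoms: none
Why: Directed ortho-metalation between the two cooperating benzyloxy groups, transmetalation to zinc and Negishi coupling (oxidative addition of zerovalent palladium into the C–Br bond, transmetalation, reductive elimination); the bulky biarylphosphine suits a tri-ortho-substituted biaryl and the arylzinc tolerates the chromenone carbonyl.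

**Step 5**
Reactants: 10 5,7-bis(benzyloxy)-2-{2',6'-bis(benzyloxy)-6-methoxy-4'-[tri(propan-2-yl)silyloxy]biphenyl-3-yl}-4H-chromen-4-one
Product: 11 5,7-bis(benzyloxy)-2-[2',6'-bis(benzyloxy)-4'-hydroxy-6-methoxybiphenyl-3-yl]-4H-chromen-4-one
Conditions: TBAF, AcOH, THF, 0 to 25 °C
Reagents that add atoms: none
Why: Fluoride-induced cleavage of the aryl silyl ether, driven by the Si–F bond; the acetic acid buffer keeps the medium near neutral.

**Step 6**
Reactants: 11 5,7-bis(benzyloxy)-2-[2',6'-bis(benzyloxy)-4'-hydroxy-6-methoxybiphenyl-3-yl]-4H-chromen-4-one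
Product: 13 2,4-bis(benzyloxy)-3-{5-[5,7-bis(benzyloxy)-4-oxo-4H-chromen-2-yl]-2-methoxyphenyl}-6-hydroxybenzaldehyde, via salicyl alcohol 12 (not isolated)
Conditions: MgCl2, Et3N, paraformaldehyde, MeCN–THF, 70 °C; aq HCl work-up
Reagents that add atoms: formaldehyde (as paraformaldehyde), C=O
Why: Magnesium-mediated ortho-formylation of a phenol (Casnati–Skattebøl reaction); the magnesium phenoxide delivers formaldehyde to the ortho carbon and a second formaldehyde oxidises alcohol 12 by hydride transfer, and because the two ortho positions are equivalent only one aldehyde can form.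

**Step 7**
Reactants: 13 2,4-bis(benzyloxy)-3-{5-[5,7-bis(benzyloxy)-4-oxo-4H-chromen-2-yl]-2-methoxyphenyl}-6-hydroxybenzaldehyde; 14 1-ethynyl-4-methoxybenzene
Product: 16 (2S)-5,7-bis(benzyloxy)-6-{5-[5,7-bis(benzyloxy)-4-oxo-4H-chromen-2-yl]-2-methoxyphenyl}-2-(4-methoxyphenyl)-2,3-dihydro-4H-chromen-4-one, via (E)-chalcone 15 (not isolated)
Conditions: 14 (1.5 equiv), [Rh(cod)(OMe)]2 (2.5 mol %), dppf (5.5 mol %), toluene, 80 °C; then N-[3,5-bis(trifluoromethyl)phenyl]-N'-(9-deoxy-epi-quinidin-9-yl or 9-deoxy-epi-quinin-9-yl)thiourea (10 mol %, pseudoenantiomer matched to the required 2S configuration), toluene, 0 to 25 °C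
Reagents that add atoms: none
Why: The rhodium phenoxide of 13 inserts monovalent rhodium into the formyl C–H bond to give a five-membered acyl(hydrido)rhodium chelate, alkyne 14 inserts into Rh–H with hydride going to the aryl-bearing carbon, and C–C reductive elimination forms C3–C4 and releases (E)-chalcone 15, which the bifunctional thiourea then closes through the same phenol to form O1–C2. The closest known reaction type is the tandem alkyne hydroacylation/oxa-Michael synthesis of chroman-4-ones from salicylaldehydes, combined with the cinchona-thiourea-catalysed cyclisation of 2'-hydroxychalcones. The one ring closed, ring C of the flavanone, forms by a 6-endo-trig oxa-Michael addition. C2 is the only new stereocenter and is set by the catalyst: the thiourea hydrogen-bonds the enone carbonyl while the quinuclidine holds the phenol, so oxygen should be delivered to one face of the (E)-enone to give 2S. The step needs linear regioselectivity in the insertion, secured by the terminal alkyne and the bulky chelated acylrhodium, and closure through the correct oxygen, secured because the other ortho oxygen (the future 5-OH) is benzylated. The rhodium stage is run without added base so that 15 should stay open until the chiral catalyst is added.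

**Step 8**
Reactants: 16 (2S)-5,7-bis(benzyloxy)-6-{5-[5,7-bis(benzyloxy)-4-oxo-4H-chromen-2-yl]-2-methoxyphenyl}-2-(4-methoxyphenyl)-2,3-dihydro-4H-chromen-4-one
Product: 17 (2S)-5,7-dihydroxy-6-[5-(5,7-dihydroxy-4-oxo-4H-chromen-2-yl)-2-methoxyphenyl]-2-(4-methoxyphenyl)-2,3-dihydro-4H-chromen-4-one
Conditions: H2 (1 atm), 10% Pd/C, EtOAc–THF, 25 °C
Reagents that add atoms: none
Why: Hydrogenolysis of four benzyl ethers on palladium under neutral conditions; with no base or acid present the C2 center, which racemises by ring opening under base, should be kept, and the reaction is stopped at the calculated hydrogen uptake to spare the flavone double bond and the ring C2–O1 bond.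

**Compound list**
1 | 1-[2,4-bis(benzyloxy)-6-hydroxyphenyl]ethan-1-one | CC(=O)c1c(O)cc(OCc2ccccc2)cc1OCc1ccccc1 | starting material
2 | 3-bromo-4-methoxybenzaldehyde | COc1ccc(C=O)cc1Br | starting material
3 | (2E)-1-[2,4-bis(benzyloxy)-6-hydroxyphenyl]-3-(3-bromo-4-methoxyphenyl)prop-2-en-1-one | COc1ccc(/C=C/C(=O)c2c(O)cc(OCc3ccccc3)cc2OCc2ccccc2)cc1Br | intermediate
4 | racemic 5,7-bis(benzyloxy)-2-(3-bromo-4-methoxyphenyl)-2,3-dihydro-4H-chromen-4-one | COc1ccc(C2CC(=O)c3c(OCc4ccccc4)cc(OCc4ccccc4)cc3O2)cc1Br | intermediate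
5 | 5,7-bis(benzyloxy)-2-(3-bromo-4-methoxyphenyl)-4H-chromen-4-one | COc1ccc(-c2cc(=O)c3c(OCc4ccccc4)cc(OCc4ccccc4)cc3o2)cc1Br | intermediate
6 | 3,5-bis(benzyloxy)phenol | Oc1cc(OCc2ccccc2)cc(OCc2ccccc2)c1 | starting material
7 | [3,5-bis(benzyloxy)phenoxy]tri(propan-2-yl)silane | CC(C)[Si](Oc1cc(OCc2ccccc2)cc(OCc2ccccc2)c1)(C(C)C)C(C)C | intermediate
8 | {2,6-bis(benzyloxy)-4-[tri(propan-2-yl)silyloxy]phenyl}lithium | CC(C)[Si](Oc1cc(OCc2ccccc2)c([Li])c(OCc2ccccc2)c1)(C(C)C)C(C)C | intermediate
9 | {2,6-bis(benzyloxy)-4-[tri(propan-2-yl)silyloxy]phenyl}zinc chloride | CC(C)[Si](Oc1cc(OCc2ccccc2)c([Zn]Cl)c(OCc2ccccc2)c1)(C(C)C)C(C)C | intermediate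
10 | 5,7-bis(benzyloxy)-2-{2',6'-bis(benzyloxy)-6-methoxy-4'-[tri(propan-2-yl)silyloxy]biphenyl-3-yl}-4H-chromen-4-one | COc1ccc(-c2cc(=O)c3c(OCc4ccccc4)cc(OCc4ccccc4)cc3o2)cc1-c1c(OCc2ccccc2)cc(O[Si](C(C)C)(C(C)C)C(C)C)cc1OCc1ccccc1 | intermediate
11 | 5,7-bis(benzyloxy)-2-[2',6'-bis(benzyloxy)-4'-hydroxy-6-methoxybiphenyl-3-yl]-4H-chromen-4-one | COc1ccc(-c2cc(=O)c3c(OCc4ccccc4)cc(OCc4ccccc4)cc3o2)cc1-c1c(OCc2ccccc2)cc(O)cc1OCc1ccccc1 | intermediate
12 | 5,7-bis(benzyloxy)-2-[2',6'-bis(benzyloxy)-4'-hydroxy-3'-(hydroxymethyl)-6-methoxybiphenyl-3-yl]-4H-chromen-4-one | COc1ccc(-c2cc(=O)c3c(OCc4ccccc4)cc(OCc4ccccc4)cc3o2)cc1-c1c(OCc2ccccc2)cc(O)c(CO)c1OCc1ccccc1 | intermediate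
13 | 2,4-bis(benzyloxy)-3-{5-[5,7-bis(benzyloxy)-4-oxo-4H-chromen-2-yl]-2-methoxyphenyl}-6-hydroxybenzaldehyde | COc1ccc(-c2cc(=O)c3c(OCc4ccccc4)cc(OCc4ccccc4)cc3o2)cc1-c1c(OCc2ccccc2)cc(O)c(C=O)c1OCc1ccccc1 | intermediate
14 | 1-ethynyl-4-methoxybenzene | C#Cc1ccc(OC)cc1 | starting material
15 | (2E)-1-(2,4-bis(benzyloxy)-3-{5-[5,7-bis(benzyloxy)-4-oxo-4H-chromen-2-yl]-2-methoxyphenyl}-6-hydroxyphenyl)-3-(4-methoxyphenyl)prop-2-en-1-one | COc1ccc(/C=C/C(=O)c2c(O)cc(OCc3ccccc3)c(-c3cc(-c4cc(=O)c5c(OCc6ccccc6)cc(OCc6ccccc6)cc5o4)ccc3OC)c2OCc2ccccc2)cc1 | intermediate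
16 | (2S)-5,7-bis(benzyloxy)-6-{5-[5,7-bis(benzyloxy)-4-oxo-4H-chromen-2-yl]-2-methoxyphenyl}-2-(4-methoxyphenyl)-2,3-dihydro-4H-chromen-4-one | COc1ccc([C@@H]2CC(=O)c3c(cc(OCc4ccccc4)c(-c4cc(-c5cc(=O)c6c(OCc7ccccc7)cc(OCc7ccccc7)cc6o5)ccc4OC)c3OCc3ccccc3)O2)cc1 | intermediate
17 | (2S)-5,7-dihydroxy-6-[5-(5,7-dihydroxy-4-oxo-4H-chromen-2-yl)-2-methoxyphenyl]-2-(4-methoxyphenyl)-2,3-dihydro-4H-chromen-4-one | COc1ccc([C@@H]2CC(=O)c3c(cc(O)c(-c4cc(-c5cc(=O)c6c(O)cc(O)cc6o5)ccc4OC)c3O)O2)cc1 | target

**Step count and risks**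
Total steps: 8. Longest linear sequence: 7 steps (1 → 3 → 5 → 10 → 11 → 13 → 16 → 17).

Steps most likely to fail:

1. Step 7. The oxa-Michael closure may show poor facial selectivity, or lose it by reversible ring opening. The chalcone may also close without the chiral catalyst during the hot rhodium stage. The doubly ortho-substituted aldehyde may undergo hydroacylation slowly or with the wrong insertion regiochemistry. The fallback sets out from 13 and comes back at 16. Ethynylmagnesium bromide (excess, THF, 0 °C) would add to 13 to give propargylic alcohol F1. MnO2 (CH2Cl2, 25 °C) would oxidise it to ynone F2. Et2NH in EtOH (amine conjugate addition, then 6-endo closure by the phenol with loss of the amine) would give the 2-unsubstituted chromone F3. Conjugate arylation of F3 with 4-methoxyphenylboronic acid (Pd(OCOCF3)2, the t-BuPyOx enantiomer that gives the 2S product, NH4PF6, water, ClCH2CH2Cl, 60 °C) would then give 16. In this fallback C2 is set by catalyst-controlled aryl transfer instead of C–O closure, and the flavone enone, already aryl-substituted at its β-carbon, should stay untouched.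

2. Step 4. Benzylic deprotonation with [1,2]-Wittig rearrangement may compete with ring lithiation, or transmetalation and reductive elimination may stall at the tri-ortho-substituted biaryl. The fallback sets out from 7 and 5 and comes back at 10. NBS (MeCN, 0 °C) should brominate 7 between the two benzyloxy groups, the silyl ether shielding the other positions, to give aryl bromide F4. Miyaura borylation of 5 (B2pin2, Pd(dppf)Cl2, KOAc, dioxane, 90 °C) would give boronate F5. Suzuki–Miyaura coupling of F4 with F5 (Pd(OAc)2, SPhos, K3PO4, toluene–water, 90 °C) would give 10.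

3. Step 8. Over-reduction may occur (saturation of the flavone C2=C3 bond, or hydrogenolytic opening of the benzylic C2–O1 bond), or the hindered 5-O-benzyl group may cleave incompletely. The fallback sets out from 16 and comes back at 17. Lewis-acid debenzylation with BCl3 and pentamethylbenzene as benzyl-cation scavenger (CH2Cl2, −78 °C, quenched cold with MeOH) would remove the four benzyl groups without hydrogen; the low temperature is meant to keep the methyl ethers and the C2–O1 bond intact. No new compound arises (entry F0).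

**Further compounds**
F1 | step 7 | 5,7-bis(benzyloxy)-2-[2',6'-bis(benzyloxy)-4'-hydroxy-3'-(1-hydroxyprop-2-yn-1-yl)-6-methoxybiphenyl-3-yl]-4H-chromen-4-one (racemic) | C#CC(O)c1c(O)cc(OCc2ccccc2)c(-c2cc(-c3cc(=O)c4c(OCc5ccccc5)cc(OCc5ccccc5)cc4o3)ccc2OC)c1OCc1ccccc1
F2 | step 7 | 5,7-bis(benzyloxy)-2-[2',6'-bis(benzyloxy)-4'-hydroxy-6-methoxy-3'-(prop-2-ynoyl)biphenyl-3-yl]-4H-chromen-4-one | C#CC(=O)c1c(O)cc(OCc2ccccc2)c(-c2cc(-c3cc(=O)c4c(OCc5ccccc5)cc(OCc5ccccc5)cc4o3)ccc2OC)c1OCc1ccccc1
F3 | step 7 | 5,7-bis(benzyloxy)-6-{5-[5,7-bis(benzyloxy)-4-oxo-4H-chromen-2-yl]-2-methoxyphenyl}-4H-chromen-4-one | O=c1ccoc2cc(OCc3ccccc3)c(-c3cc(-c4cc(=O)c5c(OCc6ccccc6)cc(OCc6ccccc6)cc5o4)ccc3OC)c(OCc3ccccc3)c12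
F4 | step 4 | [3,5-bis(benzyloxy)-4-bromophenoxy]tri(propan-2-yl)silane | CC(C)[Si](Oc1cc(OCc2ccccc2)c(Br)c(OCc2ccccc2)c1)(C(C)C)C(C)C
F5 | step 4 | 5,7-bis(benzyloxy)-2-[4-methoxy-3-(4,4,5,5-tetramethyl-1,3,2-dioxaborolan-2-yl)phenyl]-4H-chromen-4-one | COc1ccc(-c2cc(=O)c3c(OCc4ccccc4)cc(OCc4ccccc4)cc3o2)cc1B1OC(C)(C)C(C)(C)O1
F0 | step 8 | none | none
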